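**Retrosynthetic overview**
- Target 17 comes from depside 14 by methylation of its one unchelated phenol (ring A O-4), hydrolysis of both dioxolanes and hydrogenolysis of the benzyl ester.
- Feature used: the ester carbonyl carbon bonded to O-4 of ring B is also C1 of a linear chain with carbonyls at C3, C5 and C7 (C9 ketalized). Its C2-to-C7 aldol fold is ring A, so the ester C–O bond and the ring A C1–C6 bond are cut together, back to acylketene 11 and phenol 10.
- Ring B is formed first (step 5) from diketo-dioxinone 6 by amine-induced closure to benzodioxinone 8, which benzyl alcohol opens to phenol 10 (step 6). Ring A is formed second (step 7), on the ring B oxygen, from a second portion of 6.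
- 6 comes from dioxinone 4 by two acylations at the methyl terminus: acetyl chloride, then Weinreb amide 3 made from ethyl 3-oxooctanoate.

Key step: step 7

Assumption: Microphyllinsaure is taken as microphyllinic acid as drawn; it has no stereocentre, so no stereocontrol is needed. Aldol adducts 7 (racemic) and 13 (diastereomer mixture) are transient and lose their centres on aromatization.

**Step 1**
Reactants: 1 ethyl 3-oxooctanoate
Product: 2 ethyl 2-(2-pentyl-1,3-dioxolan-2-yl)acetate
Conditions: HOCH2CH2OH, pTsOH·H2O (cat.), PhMe, reflux, Dean–Stark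
Reagents that add atoms: ethylene glycol, OCCO
Why: acid-catalysed ketalization of the ketone of a β-keto ester with azeotropic removal of water should give the dioxolane and leave the ester untouched.

**Step 2**
Reactants: 2 ethyl 2-(2-pentyl-1,3-dioxolan-2-yl)acetate
Product: 3 N-methoxy-N-methyl-2-(2-pentyl-1,3-dioxolan-2-yl)acetamide
Conditions: MeNH(OMe)·HCl, iPrMgCl, THF, −20 to 0 °C; aq. NH4Cl
Reagents that add atoms: N,O-dimethylhydroxylamine hydrochloride, CNOC.Cl
Why: aminolysis of the ester by the chloromagnesium amide of N,O-dimethylhydroxylamine (Weinreb amide formation) should proceed at low temperature, where this weakly basic amide does not open the β-ketal by elimination.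

**Step 3**
Reactants: 4 2,2,6-trimethyl-4H-1,3-dioxin-4-one
Product: 5 2,2-dimethyl-6-(2-oxopropyl)-4H-1,3-dioxin-4-one
Conditions: LiN(SiMe3)2, THF, −78 °C; AcCl (0.5 equiv), −78 °C; aq. NH4Cl
Reagents that add atoms: acetyl chloride, CC(=O)Cl
Why: γ-deprotonation gives the lithium dienolate, which should undergo C-acylation at the methyl terminus (vinylogous Claisen condensation), the excess dienolate absorbing the acidic proton of the product.

**Step 4**
Reactants: 5 2,2-dimethyl-6-(2-oxopropyl)-4H-1,3-dioxin-4-one; 3 N-methoxy-N-methyl-2-(2-pentyl-1,3-dioxolan-2-yl)acetamide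
Product: 6 2,2-dimethyl-6-[2,4-dioxo-5-(2-pentyl-1,3-dioxolan-2-yl)pentyl]-4H-1,3-dioxin-4-one
Conditions: LiN(iPr)2 (2.5 equiv), THF, −78 °C; then 3, −78 to −40 °C; aq. NH4Cl
Reagents that add atoms: none
Why: the dianion of 5 should react at its terminal carbon with the Weinreb amide (Claisen-type acylation), the chelated tetrahedral intermediate preventing over-addition and the product being protected as its enolate until the buffered quench.

**Step 5**
Reactants: 6 2,2-dimethyl-6-[2,4-dioxo-5-(2-pentyl-1,3-dioxolan-2-yl)pentyl]-4H-1,3-dioxin-4-one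
Product: 8 7-hydroxy-2,2-dimethyl-5-[(2-pentyl-1,3-dioxolan-2-yl)methyl]-4H-1,3-benzodioxin-4-one, via bicyclic aldol adduct 7 (not isolated)
Conditions: Et3N (3 equiv), CH2Cl2, rt; AcOH wash
Reagents that add atoms: none
Why: amine-promoted intramolecular aldol condensation of a diketo-dioxinone (cycloaromatization), in which C5 of the dioxinone adds to the distal side-chain ketone in a six-membered closure and loss of water gives the acetonide-masked resorcylate without any ketene being formed, while the dioxolane keeps the remaining carbonyl out of the fold.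

**Step 6**
Reactants: 8 7-hydroxy-2,2-dimethyl-5-[(2-pentyl-1,3-dioxolan-2-yl)methyl]-4H-1,3-benzodioxin-4-one; 9 benzyl alcohol
Product: 10 benzyl 2,4-dihydroxy-6-[(2-pentyl-1,3-dioxolan-2-yl)methyl]benzoate
Conditions: BnOH (5 equiv), NaH (2.5 equiv), THF, 0 to 50 °C; aq. NH4Cl
Reagents that add atoms: none
Why: alkoxide transesterification of a benzodioxinone, in which sodium benzyloxide adds to the ring carbonyl and the opened hemiketal loses acetone to leave the benzyl salicylate, the dioxolane being stable to base.

**Step 7**
Reactants: 6 2,2-dimethyl-6-[2,4-dioxo-5-(2-pentyl-1,3-dioxolan-2-yl)pentyl]-4H-1,3-dioxin-4-one; 10 benzyl 2,4-dihydroxy-6-[(2-pentyl-1,3-dioxolan-2-yl)methyl]benzoate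
Product: 14 bis-ketal benzyl ester of 4-O-demethylmicrophyllinic acid, via acylketene 11 (not isolated), via aryl trioxo ester 12 (not isolated), via aryl aldol adduct 13 (not isolated)
Conditions: 10 (1.5 equiv), PhMe, 110 °C, slow addition of 6; cool; Et3N (2 equiv), CH2Cl2, 0 °C to rt; AcOH quench
Reagents that add atoms: none
Why: Proposed new method: heating 6 causes retro-[4+2] loss of acetone to acylketene 11, whose ketene carbon is attacked by the free 4-hydroxyl of 10 to form the depside C–O bond (12), and Et3N then lets the C2 methylene of 12 add to the C7 ketone in a 6-(enolexo)-exo-trig aldol addition that forms the C1–C6 bond of ring A (13), after which loss of water and enolization give the aromatic ring of 14. The closest known reaction type is the thermolysis of diketo-dioxinones with alcohols followed by base-induced aldol aromatization to alkyl resorcylates, together with the acetoacetylation of phenols by thermolysis of simple dioxinones; new here is that the trapping hydroxyl is phenolic and that an aryl ester has to survive the aldol stage. No stereocentre persists, because the two centres of 13 are lost on aromatization. Site selectivity between the two hydroxyls of 10 is expected because the 2-hydroxyl is held in a hydrogen bond to the benzyl ester carbonyl and is flanked by it, whereas the 4-hydroxyl is free and unhindered. Aldol closure should be favoured over Claisen or pyranone closure, both of which would expel the aryloxide, by a weak amine base in an aprotic solvent at or below room temperature, where C2 (between ester and ketone) is the nucleophile and the C7 ketone the most electrophilic carbonyl, while the dioxolane keeps the C9 carbonyl out of the fold. Separating the heating stage from the base stage ensures that the new phenols of ring A never meet the ketene.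

**Step 8**
Reactants: 14 bis-ketal benzyl ester of 4-O-demethylmicrophyllinic acid
Product: 15 bis-ketal benzyl ester of microphyllinic acid (ring A 4-O-methyl ether)
Conditions: TMSCHN2 (1.2 equiv), iPr2NEt (cat.), MeCN/MeOH (9:1), 0 °C to rt; AcOH quench
Reagents that add atoms: trimethylsilyldiazomethane, C[Si](C)(C)C=[N+]=[N-]
Why: O-methylation by a diazoalkane is governed by phenol acidity, so only the unchelated 4-hydroxyl of ring A (para to the ester carbonyl) should react while the two hydroxyls hydrogen-bonded to ester carbonyls stay untouched, and the near-neutral medium spares the depside ester.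

**Step 9**
Reactants: 15 bis-ketal benzyl ester of microphyllinic acid
Product: 16 benzyl microphyllinate (benzyl 2-hydroxy-4-{[2-hydroxy-4-methoxy-6-(2-oxoheptyl)benzoyl]oxy}-6-(2-oxoheptyl)benzoate)
Conditions: 1 M aq. HCl/THF (1:4), rt, stopped at full conversion; aq. NaHCO3
Reagents that add atoms: water, O
Why: acid-catalysed hydrolysis of the two dioxolanes (ketal hydrolysis) should release both ketones under conditions that leave the aryl ester, the benzyl ester and the methyl ether intact, short exposure at room temperature limiting enol lactonization.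

**Step 10**
Reactants: 16 benzyl microphyllinate
Product: 17 microphyllinic acid (target)
Conditions: H2 (1 atm), Pd/C, EtOAc, rt
Reagents that add atoms: none
Why: hydrogenolysis of the benzyl ester over Pd/C is neutral, so the aliphatic ketones, the depside ester and the phenols should survive and the free keto acid is not exposed to acid that would close it to a lactol or isocoumarin.

**Compound list**
1 | ethyl 3-oxooctanoate | CCCCCC(=O)CC(=O)OCC | starting material
2 | ethyl 2-(2-pentyl-1,3-dioxolan-2-yl)acetate | CCCCCC1(CC(=O)OCC)OCCO1 | intermediate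
3 | N-methoxy-N-methyl-2-(2-pentyl-1,3-dioxolan-2-yl)acetamide | CCCCCC1(CC(=O)N(C)OC)OCCO1 | intermediate
4 | 2,2,6-trimethyl-4H-1,3-dioxin-4-one | CC1=CC(=O)OC(C)(C)O1 | starting material
5 | 2,2-dimethyl-6-(2-oxopropyl)-4H-1,3-dioxin-4-one | CC(=O)CC1=CC(=O)OC(C)(C)O1 | intermediate
6 | 2,2-dimethyl-6-[2,4-dioxo-5-(2-pentyl-1,3-dioxolan-2-yl)pentyl]-4H-1,3-dioxin-4-one | CC1(C)OC(=O)C=C(CC(=O)CC(=O)CC2(CCCCC)OCCO2)O1 | intermediate
7 | bicyclic aldol adduct, 5-hydroxy-2,2-dimethyl-5-[(2-pentyl-1,3-dioxolan-2-yl)methyl]-5,6-dihydro-4H-1,3-benzodioxine-4,7(8H)-dione (racemic; formed in the flask, not isolated) | CC1(C)OC(=O)C2=C(CC(=O)CC2(O)CC2(CCCCC)OCCO2)O1 | intermediate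
8 | 7-hydroxy-2,2-dimethyl-5-[(2-pentyl-1,3-dioxolan-2-yl)methyl]-4H-1,3-benzodioxin-4-one | CC1(C)OC(=O)c2c(CC3(CCCCC)OCCO3)cc(O)cc2O1 | intermediate
9 | benzyl alcohol | OCc1ccccc1 | starting material
10 | benzyl 2,4-dihydroxy-6-[(2-pentyl-1,3-dioxolan-2-yl)methyl]benzoate | CCCCCC1(Cc2cc(O)cc(O)c2C(=O)OCc2ccccc2)OCCO1 | intermediate
11 | acylketene, 8-(2-pentyl-1,3-dioxolan-2-yl)oct-1-ene-1,3,5,7-tetraone (formed in the flask, not isolated) | O=C=CC(=O)CC(=O)CC(=O)CC1(CCCCC)OCCO1 | intermediate
12 | aryl trioxo ester, benzyl 2-hydroxy-4-{[3,5,7-trioxo-8-(2-pentyl-1,3-dioxolan-2-yl)octanoyl]oxy}-6-[(2-pentyl-1,3-dioxolan-2-yl)methyl]benzoate (formed in the flask, not isolated) | CCCCCC1(CC(=O)CC(=O)CC(=O)CC(=O)Oc2cc(O)c(C(=O)OCc3ccccc3)c(CC3(CCCCC)OCCO3)c2)OCCO1 | intermediate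
13 | aryl aldol adduct, the 2-hydroxy-4,6-dioxo-2-[(2-pentyl-1,3-dioxolan-2-yl)methyl]cyclohexane-1-carboxylate of phenol 10 at O-4 (diastereomer mixture, racemic; formed in the flask, not isolated) | O=C(Oc1cc(O)c(C(=O)OCc2ccccc2)c(CC2(CCCCC)OCCO2)c1)C1C(=O)CC(=O)CC1(O)CC1(CCCCC)OCCO1 | intermediate
14 | bis-ketal benzyl ester of 4-O-demethylmicrophyllinic acid | CCCCCC1(Cc2cc(OC(=O)c3c(O)cc(O)cc3CC3(CCCCC)OCCO3)cc(O)c2C(=O)OCc2ccccc2)OCCO1 | intermediate
15 | bis-ketal benzyl ester of microphyllinic acid | CCCCCC1(Cc2cc(OC(=O)c3c(O)cc(OC)cc3CC3(CCCCC)OCCO3)cc(O)c2C(=O)OCc2ccccc2)OCCO1 | intermediate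
16 | benzyl microphyllinate | CCCCCC(=O)Cc1cc(OC(=O)c2c(O)cc(OC)cc2CC(=O)CCCCC)cc(O)c1C(=O)OCc1ccccc1 | intermediate
17 | microphyllinic acid | CCCCCC(=O)Cc1cc(OC(=O)c2c(O)cc(OC)cc2CC(=O)CCCCC)cc(O)c1C(=O)O | target

**Step count**
Total steps: 10. Longest linear sequence: 9 steps (1 → 2 → 3 → 6 → 8 → 10 → 14 → 15 → 16 → 17).

**Steps most likely to fail**

1. Step 7 (the step marked as a proposed new method).
 - What may go wrong: capture of the ketene by the weakly nucleophilic phenol may be outrun by intramolecular closure of the acylketene to a 4-hydroxy-2-pyranone. At the base stage the aryloxide may be expelled by Claisen or lactone closure, or by ketene re-formation, before the aldol closes.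
 - Fallback (known chemistry): this gives up the ketene capture and makes the ester bond by classical depside esterification. It sets out from 10. Methylation of the unchelated 4-hydroxyl (MeI, K2CO3, acetone, rt) should give benzyl 2-hydroxy-4-methoxy-6-[(2-pentyl-1,3-dioxolan-2-yl)methyl]benzoate F1. Hydrogenolysis (H2, Pd/C, EtOAc) should give 2-hydroxy-4-methoxy-6-[(2-pentyl-1,3-dioxolan-2-yl)methyl]benzoic acid F2. Steglich esterification of F2 with the free 4-hydroxyl of a second portion of 10 (DCC, DMAP cat., CH2Cl2, 0 °C to rt) should give 15 directly, where the route is rejoined before step 9.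

2. Step 4.
 - What may go wrong: the dianion may act as a base toward the α-methylene of the amide, causing proton transfer and eliminative opening of the dioxolane, so that acyl transfer stays incomplete.
 - Fallback: the acylation is replaced by an aldol addition followed by oxidation. It sets out from 2. Reduction (iBu2AlH, CH2Cl2, −78 °C) should give 2-(2-pentyl-1,3-dioxolan-2-yl)acetaldehyde F3. Addition of the dianion of 5 (LiN(iPr)2, THF, −78 °C) should give racemic 6-[4-hydroxy-2-oxo-5-(2-pentyl-1,3-dioxolan-2-yl)pentyl]-2,2-dimethyl-4H-1,3-dioxin-4-one F4. Dess–Martin oxidation (NaHCO3, CH2Cl2) should give 6, where the route is rejoined.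

3. Step 6.
 - What may go wrong: under the basic conditions the 7-hydroxyl is deprotonated, and the phenoxide para to the ring carbonyl donates into it, so that addition of benzyloxide may stall and forcing conditions may be needed.
 - Fallback: the ring B ester is made by ketene capture and not by opening of the acetonide, so steps 5 and 6 are bypassed. It sets out from 6. Heating 6 with benzyl alcohol 9 (PhMe, 110 °C) should give, by loss of acetone and capture of acylketene 11 by the alcohol, benzyl 3,5,7-trioxo-8-(2-pentyl-1,3-dioxolan-2-yl)octanoate F5. Et3N (CH2Cl2, rt) should close it to the cyclic aldol adduct benzyl 2-hydroxy-4,6-dioxo-2-[(2-pentyl-1,3-dioxolan-2-yl)methyl]cyclohexane-1-carboxylate F6 (diastereomer mixture, racemic), which should lose water and enolize to 10, where the route is rejoined before step 7.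

**Further compounds**
F1 | step 7 | benzyl 2-hydroxy-4-methoxy-6-[(2-pentyl-1,3-dioxolan-2-yl)methyl]benzoate | CCCCCC1(Cc2cc(OC)cc(O)c2C(=O)OCc2ccccc2)OCCO1
F2 | step 7 | 2-hydroxy-4-methoxy-6-[(2-pentyl-1,3-dioxolan-2-yl)methyl]benzoic acid | CCCCCC1(Cc2cc(OC)cc(O)c2C(=O)O)OCCO1
F3 | step 4 | 2-(2-pentyl-1,3-dioxolan-2-yl)acetaldehyde | CCCCCC1(CC=O)OCCO1
F4 | step 4 | 6-[4-hydroxy-2-oxo-5-(2-pentyl-1,3-dioxolan-2-yl)pentyl]-2,2-dimethyl-4H-1,3-dioxin-4-one (racemic) | CC1(C)OC(=O)C=C(CC(=O)CC(O)CC2(CCCCC)OCCO2)O1
F5 | step 6 | benzyl 3,5,7-trioxo-8-(2-pentyl-1,3-dioxolan-2-yl)octanoate | O=C(CC(=O)CC(=O)CC(=O)CC1(CCCCC)OCCO1)OCc1ccccc1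
F6 | step 6 | benzyl 2-hydroxy-4,6-dioxo-2-[(2-pentyl-1,3-dioxolan-2-yl)methyl]cyclohexane-1-carboxylate (diastereomer mixture, racemic) | O=C(OCc1ccccc1)C1C(=O)CC(=O)CC1(O)CC1(CCCCC)OCCO1
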